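In its chair the 1,2-dioxane ring (O1, O2, C3–C6) holds C3–CH2CO2H and C6–CH3 axial, and C4–CH3 and the C6 chain equatorial. C3 and C6 each carry a peroxide oxygen. The ring is therefore read as the H2O2 adduct of a 1,4-keto aldehyde whose central bond is C4–C5. In one flask a chiral-pool bromomethyl ketone is joined to propanal by enantioselective photoredox/enamine alkylation (C4–C5, sets C4). The keto aldehyde is then closed with H2O2/MeOH to a 3,6-dimethoxy-1,2-dioxane (O1–C6, O2–C3). C4 then steers two axial peroxycarbenium captures: methyl at C6, acetic acid at C3.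

Key step: step 5

Assumption: ketene bis(trimethylsilyl) acetal is taken as a purchasable reagent (otherwise one step from trimethylsilyl acetate, LDA, TMSCl). Atom numbers follow the dioxane ring (O1 on C6, O2 on C3); C7 and C8 are the first side-chain carbons, and C2 and C1 the acetic acid carbons.

Step 1
Reactants: 1 (8-bromooctyl)benzene; 2 (S)-3-bromo-2-methylpropan-1-ol
Product: 4 (R)-2-methyl-11-phenylundecan-1-ol, via 8-phenyloctylmagnesium bromide 3 (not isolated)
Conditions: 1 (2.2 equiv), Mg, THF, reflux; then 2, Li2CuCl4 (3 mol %), THF, −78 °C to rt; aq NH4Cl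
Reagents that add atoms: none
Why: Copper-catalysed Kochi-type sp3–sp3 cross-coupling of a primary Grignard reagent with a primary bromide; one equivalent of 3 is spent on the free hydroxyl, and C8 comes unchanged from the chiral pool because it is not a reacting centre (S becomes R only through the CIP ranking).

Step 2
Reactants: 4 (R)-2-methyl-11-phenylundecan-1-ol
Product: 5 [(10R)-11-iodo-10-methylundecyl]benzene
Conditions: I2, PPh3, imidazole, CH2Cl2, 0 °C to rt
Reagents that add atoms: iodine, II
Why: Appel-type iodination (Garegg–Samuelsson conditions) converts the primary alcohol into the iodide by SN2 at CH2 without touching C8.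

Step 3
Reactants: 5 [(10R)-11-iodo-10-methylundecyl]benzene; 6 ethyl vinyl ether
Product: 8 (4R)-2-ethoxy-4-methyl-13-phenyltridec-1-ene, via 1-ethoxyvinyllithium 7 (not isolated)
Conditions: 6, t-BuLi, THF, −78 to 0 °C; then 5, DMPU, −78 °C to rt
Reagents that add atoms: none
Why: Alkylation of an α-lithiated enol ether (acyl anion equivalent) by SN2 at the primary iodide brings in the ketone carbon C6 and the future C5 as a regiodefined terminal enol ether.

Step 4
Reactants: 8 (4R)-2-ethoxy-4-methyl-13-phenyltridec-1-ene
Product: 9 (4R)-1-bromo-4-methyl-13-phenyltridecan-2-one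
Conditions: NBS, THF/H2O 4:1, 0 °C, dark
Reagents that add atoms: N-bromosuccinimide, O=C1CCC(=O)N1Br; water, O
Why: Electrophilic bromination of the enol ether at its terminal carbon, capture of the oxocarbenium ion by water and loss of ethanol (bromohydration of an enol ether) should give the bromomethyl ketone as the only regioisomer.

Step 5
Reactants: 9 (4R)-1-bromo-4-methyl-13-phenyltridecan-2-one; 10 propanal
Product: 12 (4S)-3,6-dimethoxy-4-methyl-6-[(2R)-2-methyl-11-phenylundecyl]-1,2-dioxane (anomeric mixture at C3 and C6), via keto aldehyde 11 (not isolated)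
Conditions: stage a: 10 (3 equiv), (2S,5R)-2-tert-butyl-3,5-dimethylimidazolidin-4-one·HOTf (20 mol %), Ru(bpy)3Cl2 (0.5 mol %), 2,6-lutidine (1.1 equiv), DMF, visible light, 23 °C; excess 10 removed in vacuo; stage b, same flask: MeOH, urea·H2O2 (6 equiv), Sc(OTf)3 (20 mol %), 0 °C to rt
Reagents that add atoms: hydrogen peroxide (from urea·H2O2), OO; methanol, CO
Why: The reduced photocatalyst cleaves the C–Br bond of 9 to the electrophilic α-keto radical at C5, which adds to C4 of the E-enamine formed from 10 and the imidazolidinone, and oxidation of the α-amino radical followed by hydrolysis releases 11 and the amine (C4–C5 made). Once the excess of 10 is stripped off, H2O2 and MeOH add to the C6 ketone under Sc(OTf)3 catalysis to give the methoxy hydroperoxide (O1–C6 made), its OOH group closes onto the C3 aldehyde, and the lactol hydroxyl is exchanged for methoxy to give 12. Both halves are known reaction types, namely the dual photoredox/enamine α-alkylation of aldehydes with α-bromo carbonyl compounds and the acid-catalysed perketalisation of ketones and 1,4-dicarbonyl compounds with H2O2, here run in one flask. The only ring closed is the 1,2-dioxane, by reversible 6-exo-trig addition of the hydroperoxide oxygen to the carbonyl (or oxocarbenium) carbon. C4 is the only lasting new stereocentre and is set by the catalyst, whose tert-butyl group fixes the enamine conformation and whose ring methyl group in the (2S,5R) series shields the Si face, so that the radical enters from the Re face and gives 4S, while C3 and C6 arise as anomeric mixtures that steps 6 and 7 erase and C8 is untouched. The step needs radical formation only at the α-bromo ketone (the sole reducible group), no epimerisation at C4 (buffered, weakly acidic medium) and the six-membered peroxide rather than the five-membered 2,5-dimethoxytetrahydrofuran, which the 1,4-spacing of the two carbonyl groups, the higher nucleophilicity of H2O2 and its excess should secure.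

Step 6
Reactants: 12 (4S)-3,6-dimethoxy-4-methyl-6-[(2R)-2-methyl-11-phenylundecyl]-1,2-dioxane
Product: 13 (4S,6R)-3-methoxy-4,6-dimethyl-6-[(2R)-2-methyl-11-phenylundecyl]-1,2-dioxane (anomeric mixture at C3)
Conditions: AlMe3 (3 equiv), CH2Cl2, −78 to −30 °C; aq Rochelle salt
Reagents that add atoms: trimethylaluminium, C[Al](C)C
Why: Proposed new method: AlMe3 binds the C6 methoxy group and ionises the ketal carbon to the tertiary peroxycarbenium ion C6=O1(+), which forms far more easily than the secondary ion at the C3 acetal, and the methylaluminate counter-ion transfers CH3 along the axial trajectory of the half-chair that keeps C4–CH3 pseudoequatorial (chair-like transition state), so that C6–CH3 ends up axial and trans to C4–CH3 (6R) and the long chain equatorial; the closest known reaction types are the AlMe3 substitution of cyclic ketals through oxocarbenium ions, which installs axial angular methyl groups in cyclic ethers, and the Lewis-acid displacement of 3-alkoxy-1,2-dioxolanes and 3-alkoxy-1,2-dioxanes by allylsilanes and silyl enol ethers through peroxycarbenium ions, and low-temperature organoaluminium reagents are tolerated by dialkyl peroxide bridges in related C-alkylations next to a peroxide ring.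

Step 7
Reactants: 13 (4S,6R)-3-methoxy-4,6-dimethyl-6-[(2R)-2-methyl-11-phenylundecyl]-1,2-dioxane
Product: 15 2-{(3S,4S,6R)-4,6-dimethyl-6-[(2R)-2-methyl-11-phenylundecyl]-1,2-dioxan-3-yl}acetic acid (CNP0181677.1), via trimethylsilyl ester 14 (not isolated)
Conditions: CH2=C(OTMS)2 (3 equiv), TMSOTf (0.2 equiv), CH2Cl2, −78 °C; then pH 4 buffer
Reagents that add atoms: ketene bis(trimethylsilyl) acetal, C=C(O[Si](C)(C)C)O[Si](C)(C)C
Why: TMSOTf ionises the remaining peroxyacetal to the C3 peroxycarbenium ion and the silyl ketene acetal attacks it (Mukaiyama-type displacement of a peroxyacetal, a known reaction type) along the axial trajectory of the half-chair with C4–CH3 and the C6 chain pseudoequatorial, anti to the axial C4–H, which sets 3S with the acetic acid arm axial and cis to C4–CH3, and the silyl ester falls off on work-up so that no basic ester cleavage is needed.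

Compound list
1 | (8-bromooctyl)benzene | BrCCCCCCCCc1ccccc1 | starting material
2 | (S)-3-bromo-2-methylpropan-1-ol | C[C@H](CBr)CO | starting material
3 | 8-phenyloctylmagnesium bromide | Br[Mg]CCCCCCCCc1ccccc1 | intermediate
4 | (R)-2-methyl-11-phenylundecan-1-ol | C[C@H](CCCCCCCCCc1ccccc1)CO | intermediate
5 | [(10R)-11-iodo-10-methylundecyl]benzene | C[C@H](CCCCCCCCCc1ccccc1)CI | intermediate
6 | ethyl vinyl ether | C=COCC | starting material
7 | 1-ethoxyvinyllithium | [Li]C(=C)OCC | intermediate
8 | (4R)-2-ethoxy-4-methyl-13-phenyltridec-1-ene | C[C@H](CCCCCCCCCc1ccccc1)CC(=C)OCC | intermediate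
9 | (4R)-1-bromo-4-methyl-13-phenyltridecan-2-one | C[C@H](CCCCCCCCCc1ccccc1)CC(=O)CBr | intermediate
10 | propanal | CCC=O | starting material
11 | (2S,6R)-2,6-dimethyl-4-oxo-15-phenylpentadecanal | C[C@H](CCCCCCCCCc1ccccc1)CC(=O)C[C@H](C)C=O | intermediate
12 | (4S)-3,6-dimethoxy-4-methyl-6-[(2R)-2-methyl-11-phenylundecyl]-1,2-dioxane (C3, C6 anomers) | C[C@H](CCCCCCCCCc1ccccc1)CC1(OC)C[C@H](C)C(OC)OO1 | intermediate
13 | (4S,6R)-3-methoxy-4,6-dimethyl-6-[(2R)-2-methyl-11-phenylundecyl]-1,2-dioxane (C3 anomers) | C[C@H](CCCCCCCCCc1ccccc1)C[C@]1(C)C[C@H](C)C(OC)OO1 | intermediate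
14 | trimethylsilyl 2-{(3S,4S,6R)-4,6-dimethyl-6-[(2R)-2-methyl-11-phenylundecyl]-1,2-dioxan-3-yl}acetate | C[C@H](CCCCCCCCCc1ccccc1)C[C@]1(C)C[C@H](C)[C@H](CC(=O)O[Si](C)(C)C)OO1 | intermediate
15 | 2-{(3S,4S,6R)-4,6-dimethyl-6-[(2R)-2-methyl-11-phenylundecyl]-1,2-dioxan-3-yl}acetic acid | C[C@H](CCCCCCCCCc1ccccc1)C[C@]1(C)C[C@H](C)[C@H](CC(=O)O)OO1 | target

Total step count: 7. Longest linear sequence: 7 steps.

Steps most likely to fail

Step 6 (Proposed new method).
- What may go wrong: the organoaluminium reagent may attack or reductively open the O–O bond. Ionisation may also start at the C3 acetal. The C6 cation may lose a proton instead of taking up methyl. The minor C3 anomer may erode the facial selectivity.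
- Fallback with known chemistry, setting out from 11 (isolated by normal work-up after stage a of step 5) and returning at 13: the aldehyde is masked selectively with MeOH, PPTS and molecular sieves as (2S,6R)-1,1-dimethoxy-2,6-dimethyl-15-phenylpentadecan-4-one F1. Wittig methylenation (Ph3P=CH2, THF) gives [(10R,14S)-15,15-dimethoxy-10,14-dimethyl-12-methylidenepentadecyl]benzene F2. Mukaiyama–Isayama peroxidation (Co(acac)2, Et3SiH, O2) puts hydrogen on the methylidene carbon and the silylperoxy group on C6 to give triethyl{[(2S,6R)-1,1-dimethoxy-2,4,6-trimethyl-15-phenylpentadecan-4-yl]peroxy}silane F3. Catalytic TsOH·H2O in CH2Cl2 then removes the silyl group and closes the hydroperoxide onto the acetal.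
- Outcome: this should give 13 beside (4S,6S)-3-methoxy-4,6-dimethyl-6-[(2R)-2-methyl-11-phenylundecyl]-1,2-dioxane F4. The sequence has no control at C6, so the two epimers are separated by chromatography.

Step 5 (key step).
- What may go wrong: low enantioselectivity or self-condensation with the small aldehyde, epimerisation at C4 in the acidic stage, oxidation of the aldehyde by H2O2, and closure through an oxygen of methanol or water to the five-membered bis-acetal instead of the peroxide ring.
- Fallback, setting out from 8 and returning at 12: the C4–C5 bond is made oxidatively instead of reductively. SOMO-enamine coupling of 10 uses the enol ether 8 itself as π-nucleophile ((NH4)2Ce(NO3)6, the Re-face-exposing enantiomer of 5-benzyl-2-tert-butyl-3-methylimidazolidin-4-one·TFA, NaHCO3, DME/H2O, −20 °C) and gives 11, which is isolated. Ethereal H2O2 without any alcohol then converts 11 into (4S)-4-methyl-6-[(2R)-2-methyl-11-phenylundecyl]-1,2-dioxane-3,6-diol F5, a medium in which no alkoxytetrahydrofuran can form. MeOH/PPTS exchanges both hydroxyl groups to give 12.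

Step 7.
- What may go wrong: poor facial selectivity at C3 because the bulky nucleophile approaches gauche to C4–CH3, Lewis-acid ionisation of the tertiary C6–O1 bond, and protodesilylation of the ketene acetal.
- Fallback, setting out from 13 and returning at 15: the small π-nucleophile allyltrimethylsilane (SnCl4, CH2Cl2, −78 °C) installs a three-carbon handle by the same axial capture and gives (3S,4S,6R)-4,6-dimethyl-6-[(2R)-2-methyl-11-phenylundecyl]-3-(prop-2-en-1-yl)-1,2-dioxane F6. Ozonolysis in CH2Cl2/pyridine at −78 °C gives 2-{(3S,4S,6R)-4,6-dimethyl-6-[(2R)-2-methyl-11-phenylundecyl]-1,2-dioxan-3-yl}acetaldehyde F7 without a reducing work-up. Pinnick oxidation (NaClO2, NaH2PO4, 2-methylbut-2-ene) gives 15.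

Further compounds
F1 | step 6 | (2S,6R)-1,1-dimethoxy-2,6-dimethyl-15-phenylpentadecan-4-one | C[C@H](CCCCCCCCCc1ccccc1)CC(=O)C[C@H](C)C(OC)OC
F2 | step 6 | [(10R,14S)-15,15-dimethoxy-10,14-dimethyl-12-methylidenepentadecyl]benzene | C[C@H](CCCCCCCCCc1ccccc1)CC(=C)C[C@H](C)C(OC)OC
F3 | step 6 | triethyl{[(2S,6R)-1,1-dimethoxy-2,4,6-trimethyl-15-phenylpentadecan-4-yl]peroxy}silane (both C4 epimers) | C[C@H](CCCCCCCCCc1ccccc1)CC(C)(OO[Si](CC)(CC)CC)C[C@H](C)C(OC)OC
F4 | step 6 | (4S,6S)-3-methoxy-4,6-dimethyl-6-[(2R)-2-methyl-11-phenylundecyl]-1,2-dioxane | C[C@H](CCCCCCCCCc1ccccc1)C[C@@]1(C)C[C@H](C)C(OC)OO1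
F5 | step 5 | (4S)-4-methyl-6-[(2R)-2-methyl-11-phenylundecyl]-1,2-dioxane-3,6-diol | C[C@H](CCCCCCCCCc1ccccc1)CC1(O)C[C@H](C)C(O)OO1
F6 | step 7 | (3S,4S,6R)-4,6-dimethyl-6-[(2R)-2-methyl-11-phenylundecyl]-3-(prop-2-en-1-yl)-1,2-dioxane | C[C@H](CCCCCCCCCc1ccccc1)C[C@]1(C)C[C@H](C)[C@H](CC=C)OO1
F7 | step 7 | 2-{(3S,4S,6R)-4,6-dimethyl-6-[(2R)-2-methyl-11-phenylundecyl]-1,2-dioxan-3-yl}acetaldehyde | C[C@H](CCCCCCCCCc1ccccc1)C[C@]1(C)C[C@H](C)[C@H](CC=O)OO1
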